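**Retrosynthetic overview**
1. Manuifolin D, a (3R)-isoflavan, is traced back by desilylation and by reductive removal of an extra alkoxy group on C2 to a 2-alkoxyisoflavan acetal.
2. Key disconnection: retro-[4+2] of ring C across C4–C3 and O1–C2. This gives an ortho-quinone methide of ring A and an (E)-2-arylvinyl ether of ring B whose alkoxy group is the chiral auxiliary (1R,2S)-2-phenylcyclohexanol.
3. Enabling feature: O1–C8a–C4a–C4 is an ortho-hydroxybenzyl unit of the resorcinol ring A (O1 ortho and O7 para to C4a), a latent 1-oxadiene. C2 is a plain OCH2 group next to the only stereocentre C3, so a removable oxygen on C2 can invert the styrene polarity and relay chirality to C3.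
4. Ring B: the 4'-O-prenyl/5'-(1,1-dimethylallyl) pair comes from O-prenylation, aromatic Claisen rearrangement and renewed O-prenylation of 2,4-dihydroxybenzaldehyde, which also supplies ring A.
5. Ring order: rings A and B are bought as arenes; ring C is the only ring made, in the key step.

Key step: step 10

Remark: the stereocentre of the given SMILES is read as (3R). Isoflavan numbering is used (O1, C2, C3, C4, C4a, C5–C8, C8a; ring B primed).

**Step 1**
Reactants: 1 2,4-dihydroxybenzaldehyde; 2 prenyl bromide (1-bromo-3-methylbut-2-ene)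
Product: 3 2-hydroxy-4-(3-methylbut-2-enyloxy)benzaldehyde
Conditions: K2CO3 (1.05 equiv), acetone, reflux
Reagents that add atoms: none
Why: Williamson ether synthesis in which the 2-OH, hydrogen-bonded to the formyl group and less acidic, stays free, so one equivalent of weak base should alkylate only the 4-OH.

**Step 2**
Reactants: 3 2-hydroxy-4-(3-methylbut-2-enyloxy)benzaldehyde
Product: 4 4-(3-methylbut-2-enyloxy)-2-(triisopropylsilyloxy)benzaldehyde
Conditions: TIPSCl, imidazole, DMF, rt
Reagents that add atoms: triisopropylsilyl chloride, CC(C)[Si](Cl)(C(C)C)C(C)C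
Why: Standard phenol silylation, giving a bulky ether that should survive the later heat and carbonate bases and that screens C3 in the next step.

**Step 3**
Reactants: 4 4-(3-methylbut-2-enyloxy)-2-(triisopropylsilyloxy)benzaldehyde
Product: 6 4-hydroxy-5-(2-methylbut-3-en-2-yl)-2-(triisopropylsilyloxy)benzaldehyde, via ortho-dienone 5 (not isolated)
Conditions: PhNEt2, 195 °C, sealed tube
Reagents that add atoms: none
Why: Aromatic Claisen rearrangement ([3,3]-sigmatropic shift, then tautomerisation) turns the O-prenyl group into the C-bound 1,1-dimethylallyl group, and C5 should win over C3 because C3 lies between two oxygen substituents, one of them the TIPS ether, as known for 2-alkoxy-4-prenyloxybenzaldehydes.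

**Step 4**
Reactants: 6 4-hydroxy-5-(2-methylbut-3-en-2-yl)-2-(triisopropylsilyloxy)benzaldehyde; 2 prenyl bromide
Product: 7 5-(2-methylbut-3-en-2-yl)-4-(3-methylbut-2-enyloxy)-2-(triisopropylsilyloxy)benzaldehyde
Conditions: K2CO3, acetone, reflux
Reagents that add atoms: none
Why: Williamson ether synthesis on the only free phenol, which is acidic (para to the formyl group) and reacts with the unhindered primary allylic bromide far below the temperature of a second Claisen rearrangement.

**Step 5**
Reactants: 7 5-(2-methylbut-3-en-2-yl)-4-(3-methylbut-2-enyloxy)-2-(triisopropylsilyloxy)benzaldehyde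
Product: 8 {2-[(E)-2-iodoethenyl]-4-(2-methylbut-3-en-2-yl)-5-(3-methylbut-2-enyloxy)phenoxy}triisopropylsilane
Conditions: CrCl2 (6 equiv), CHI3 (2 equiv), THF, 0 °C to rt
Reagents that add atoms: iodoform, IC(I)I
Why: Takai olefination, which is E-selective for aromatic aldehydes and leaves silyl ethers, aryl allyl ethers and isolated alkenes alone.

**Step 6**
Reactants: 8 {2-[(E)-2-iodoethenyl]-4-(2-methylbut-3-en-2-yl)-5-(3-methylbut-2-enyloxy)phenoxy}triisopropylsilane; 9 (1R,2S)-trans-2-phenylcyclohexanol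
Product: 10 triisopropyl{4-(2-methylbut-3-en-2-yl)-5-(3-methylbut-2-enyloxy)-2-[(E)-2-{[(1R,2S)-2-phenylcyclohexyl]oxy}ethenyl]phenoxy}silane
Conditions: CuI (10 mol %), 3,4,7,8-tetramethyl-1,10-phenanthroline (20 mol %), Cs2CO3, toluene, 90 °C
Reagents that add atoms: none
Why: Copper-catalysed Ullmann-type C–O cross-coupling of a vinyl iodide with an alcohol, which proceeds with retention of the alkene geometry and does not touch the carbinol stereocentres.

**Step 7**
Reactants: 1 2,4-dihydroxybenzaldehyde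
Product: 11 2-hydroxy-4-(triisopropylsilyloxy)benzaldehyde
Conditions: TIPSCl (1.0 equiv), imidazole, CH2Cl2, 0 °C
Reagents that add atoms: triisopropylsilyl chloride, CC(C)[Si](Cl)(C(C)C)C(C)C
Why: Selective silylation of the more acidic and unhindered 4-OH, while the chelated 2-OH stays free.

**Step 8**
Reactants: 11 2-hydroxy-4-(triisopropylsilyloxy)benzaldehyde
Product: 12 tert-butyl 2-formyl-5-(triisopropylsilyloxy)phenyl carbonate
Conditions: Boc2O, DMAP (5 mol %), CH2Cl2, 0 °C to rt
Reagents that add atoms: di-tert-butyl dicarbonate, CC(C)(C)OC(=O)OC(=O)OC(C)(C)C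
Why: DMAP-catalysed O-acylation of the phenol, installing the carbonate that later serves as a migrating leaving group.

**Step 9**
Reactants: 12 tert-butyl 2-formyl-5-(triisopropylsilyloxy)phenyl carbonate
Product: 13 tert-butyl 2-(hydroxymethyl)-5-(triisopropylsilyloxy)phenyl carbonate
Conditions: BH3·THF, THF, 0 °C; then pH 7 buffer
Reagents that add atoms: none
Why: Borane reduction of the aldehyde runs through a neutral borate ester and not a free alkoxide, so premature Boc migration and quinone methide formation should be avoided.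

**Step 10**
Reactants: 13 tert-butyl 2-(hydroxymethyl)-5-(triisopropylsilyloxy)phenyl carbonate; 10 triisopropyl{4-(2-methylbut-3-en-2-yl)-5-(3-methylbut-2-enyloxy)-2-[(E)-2-{[(1R,2S)-2-phenylcyclohexyl]oxy}ethenyl]phenoxy}silane
Product: 16 (2S,3R)-3-[5-(2-methylbut-3-en-2-yl)-4-(3-methylbut-2-enyloxy)-2-(triisopropylsilyloxy)phenyl]-2-{[(1R,2S)-2-phenylcyclohexyl]oxy}-7-(triisopropylsilyloxy)chroman, via benzylic carbonate 14 (not isolated), via ortho-quinone methide 15 (not isolated)
Conditions: 13 (2 equiv), tBuMgCl (1.0 equiv per 13), Et2O, −78 °C to rt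
Reagents that add atoms: none
Why: tBuMgCl deprotonates the benzylic alcohol of 13, the Boc group migrates from the phenolic to the benzylic oxygen (14), and magnesium-assisted 1,4-elimination of tert-butyl carbonate releases ortho-quinone methide 15 slowly on warming, which enol ether 10 captures in an inverse-electron-demand hetero-Diels–Alder reaction that forms C4–C3 and O1–C2 in one operation and is driven by rearomatisation of ring A. The closest known reaction type is the low-temperature [4+2] cycloaddition of ortho-quinone methides generated from O-Boc salicyl alcohols with alkyl enol ethers, known both with trans-2-phenylcyclohexyl enol ethers as chiral dienophiles and with beta-aryl enol ethers as an entry to 2-alkoxyisoflavans. Ring C is closed in an intermolecular [4π+2π] mode (oxadiene O1=C8a–C4a=C4 plus C2=C3, alkoxy group endo) and is the only ring formed in the synthesis. C2 and C3 are both controlled by the auxiliary: in the s-trans enol ether conformer with the carbinol C–H eclipsing the O–vinyl bond the phenyl ring covers one face, 15 adds to the open face, and suprafacial addition carries the E geometry into the 2,3-trans relationship, so the (1R,2S)-alkoxy group should give (2S,3R); as C4 is a CH2 group the endo/exo question has no bearing on C3, and minor diastereomers can be removed by chromatography at this stage. The regioselectivity needed (methylene carbon to the aryl-bearing carbon, the reverse of what a plain styrene gives) is secured by the oxygen on C2, which puts the largest HOMO coefficient on C3, helped by the ortho-OTIPS group that twists ring B out of conjugation and mutes its opposing donor effect. Chemoselectivity rests on the enol ether being far more nucleophilic than the prenyl and 1,1-dimethylallyl alkenes and on base-triggered, acid-free conditions that leave the aryl prenyl ether and both silyl ethers alone.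

**Step 11**
Reactants: 16 (2S,3R)-3-[5-(2-methylbut-3-en-2-yl)-4-(3-methylbut-2-enyloxy)-2-(triisopropylsilyloxy)phenyl]-2-{[(1R,2S)-2-phenylcyclohexyl]oxy}-7-(triisopropylsilyloxy)chroman
Product: 17 (3R)-3-[5-(2-methylbut-3-en-2-yl)-4-(3-methylbut-2-enyloxy)-2-(triisopropylsilyloxy)phenyl]-7-(triisopropylsilyloxy)chroman
Conditions: Et3SiH (5 equiv), TMSOTf (20 mol %), 2,6-di-tert-butyl-4-methylpyridine (10 mol %), CH2Cl2, −78 °C
Reagents that add atoms: none
Why: Silyl-triflate-catalysed ionic reduction of an acetal with Et3SiH, in which the more basic exocyclic alkoxy oxygen is silylated and leaves and the cyclic oxocarbenium ion should be trapped by hydride at −78 °C before it can lose the C3 proton, so C3 stays (3R) while the C2 stereocentre and the auxiliary disappear together.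

**Step 12**
Reactants: 17 (3R)-3-[5-(2-methylbut-3-en-2-yl)-4-(3-methylbut-2-enyloxy)-2-(triisopropylsilyloxy)phenyl]-7-(triisopropylsilyloxy)chroman
Product: 18 manuifolin D, (3R)-3-[2-hydroxy-5-(2-methylbut-3-en-2-yl)-4-(3-methylbut-2-enyloxy)phenyl]chroman-7-ol
Conditions: TBAF (2.5 equiv), AcOH (2.5 equiv), THF, 0 °C
Reagents that add atoms: none
Why: Buffered fluoride desilylation frees both phenols under conditions that touch neither the aryl prenyl ether, the alkenes nor the non-acidic C3 stereocentre.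

**Compound list**
1 | 2,4-dihydroxybenzaldehyde | O=Cc1ccc(O)cc1O | starting material
2 | prenyl bromide (1-bromo-3-methylbut-2-ene) | CC(C)=CCBr | starting material
3 | 2-hydroxy-4-(3-methylbut-2-enyloxy)benzaldehyde | O=Cc1ccc(OCC=C(C)C)cc1O | intermediate
4 | 4-(3-methylbut-2-enyloxy)-2-(triisopropylsilyloxy)benzaldehyde | O=Cc1ccc(OCC=C(C)C)cc1O[Si](C(C)C)(C(C)C)C(C)C | intermediate
5 | ortho-dienone, 4-formyl-6-(2-methylbut-3-en-2-yl)-3-(triisopropylsilyloxy)cyclohexa-2,4-dien-1-one (racemic, not isolated) | O=CC1=CC(C(C)(C)C=C)C(=O)C=C1O[Si](C(C)C)(C(C)C)C(C)C | intermediate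
6 | 4-hydroxy-5-(2-methylbut-3-en-2-yl)-2-(triisopropylsilyloxy)benzaldehyde | O=Cc1cc(C(C)(C)C=C)c(O)cc1O[Si](C(C)C)(C(C)C)C(C)C | intermediate
7 | 5-(2-methylbut-3-en-2-yl)-4-(3-methylbut-2-enyloxy)-2-(triisopropylsilyloxy)benzaldehyde | O=Cc1cc(C(C)(C)C=C)c(OCC=C(C)C)cc1O[Si](C(C)C)(C(C)C)C(C)C | intermediate
8 | {2-[(E)-2-iodoethenyl]-4-(2-methylbut-3-en-2-yl)-5-(3-methylbut-2-enyloxy)phenoxy}triisopropylsilane | I/C=C/c1cc(C(C)(C)C=C)c(OCC=C(C)C)cc1O[Si](C(C)C)(C(C)C)C(C)C | intermediate
9 | (1R,2S)-trans-2-phenylcyclohexanol | O[C@@H]1CCCC[C@H]1c1ccccc1 | starting material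
10 | triisopropyl{4-(2-methylbut-3-en-2-yl)-5-(3-methylbut-2-enyloxy)-2-[(E)-2-{[(1R,2S)-2-phenylcyclohexyl]oxy}ethenyl]phenoxy}silane | O(/C=C/c1cc(C(C)(C)C=C)c(OCC=C(C)C)cc1O[Si](C(C)C)(C(C)C)C(C)C)[C@@H]1CCCC[C@H]1c1ccccc1 | intermediate
11 | 2-hydroxy-4-(triisopropylsilyloxy)benzaldehyde | O=Cc1ccc(O[Si](C(C)C)(C(C)C)C(C)C)cc1O | intermediate
12 | tert-butyl 2-formyl-5-(triisopropylsilyloxy)phenyl carbonate | O=Cc1ccc(O[Si](C(C)C)(C(C)C)C(C)C)cc1OC(=O)OC(C)(C)C | intermediate
13 | tert-butyl 2-(hydroxymethyl)-5-(triisopropylsilyloxy)phenyl carbonate | OCc1ccc(O[Si](C(C)C)(C(C)C)C(C)C)cc1OC(=O)OC(C)(C)C | intermediate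
14 | tert-butyl 2-hydroxy-4-(triisopropylsilyloxy)benzyl carbonate (present as its magnesium phenoxide, not isolated) | CC(C)(C)OC(=O)OCc1ccc(O[Si](C(C)C)(C(C)C)C(C)C)cc1O | intermediate
15 | ortho-quinone methide, 6-methylidene-3-(triisopropylsilyloxy)cyclohexa-2,4-dien-1-one (not isolated) | C=C1C=CC(O[Si](C(C)C)(C(C)C)C(C)C)=CC1=O | intermediate
16 | (2S,3R)-3-[5-(2-methylbut-3-en-2-yl)-4-(3-methylbut-2-enyloxy)-2-(triisopropylsilyloxy)phenyl]-2-{[(1R,2S)-2-phenylcyclohexyl]oxy}-7-(triisopropylsilyloxy)chroman | C=CC(C)(C)c1cc([C@@H]2[C@@H](O[C@@H]4CCCC[C@H]4c4ccccc4)Oc3cc(O[Si](C(C)C)(C(C)C)C(C)C)ccc3C2)c(O[Si](C(C)C)(C(C)C)C(C)C)cc1OCC=C(C)C | intermediate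
17 | (3R)-3-[5-(2-methylbut-3-en-2-yl)-4-(3-methylbut-2-enyloxy)-2-(triisopropylsilyloxy)phenyl]-7-(triisopropylsilyloxy)chroman | C=CC(C)(C)c1cc([C@@H]2COc3cc(O[Si](C(C)C)(C(C)C)C(C)C)ccc3C2)c(O[Si](C(C)C)(C(C)C)C(C)C)cc1OCC=C(C)C | intermediate
18 | manuifolin D, (3R)-3-[2-hydroxy-5-(2-methylbut-3-en-2-yl)-4-(3-methylbut-2-enyloxy)phenyl]chroman-7-ol | C=CC(C)(C)c1cc([C@@H]2COc3cc(O)ccc3C2)c(O)cc1OCC=C(C)C | target

**Step count**
Total step count: 12.
Longest linear sequence: 9 steps (steps 1–6 and 10–12, from 2,4-dihydroxybenzaldehyde).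

**Steps most likely to fail**

**Step 10.**
- Risk: capture of the short-lived quinone methide by the hindered, conjugated enol ether may be slower than self-condensation of the quinone methide. Facial discrimination may also erode if the s-cis conformer of the enol ether takes part.
- Fallback: the two bonds are made one after the other, by Evans alkylation and Mitsunobu etherification. It sets out from 7 and 13 and comes back at 17.
- Aldehyde 7 is homologated by a Wittig reaction with Ph3P=CHOMe to the methyl enol ether F1. This is hydrolysed with aqueous oxalic acid in THF to the arylacetaldehyde F2.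
- Pinnick oxidation (NaClO2, NaH2PO4, 2-methyl-2-butene) gives the arylacetic acid F3. Pivaloyl chloride and Et3N convert it into the mixed pivalic anhydride F4, and lithiated (R)-4-benzyloxazolidin-2-one then gives the imide F5.
- Alcohol 13 is turned by an Appel reaction (CBr4, PPh3, CH2Cl2, 0 °C) into the benzylic bromide F6.
- The chelated Z-enolate of F5 (NaHMDS, THF, −78 °C) is alkylated by F6 on the face away from the benzyl group, which should give the (R)-configured alkylated imide F7.
- LiAlH4 (THF, 0 °C) removes auxiliary and carbonate together to give the phenol alcohol F8. Mitsunobu etherification (DIAD, PPh3, THF) closes O1–C2 to 17.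

**Step 11.**
- Risk: the silyl triflate may ionise the aryl prenyl ether, and the oxocarbenium ion may lose its C3 proton with erosion of enantiopurity. Ring C may also open by endocyclic C2–O1 cleavage, or the 2'-oxygen may participate.
- Fallback: the C2 substituent is removed through a radical instead of a cation. It sets out from 16 and comes back at 17.
- Mild hydrolysis (PPTS, THF–H2O, 40 °C) gives the lactol F9 and returns the auxiliary.
- Neutral thiolation with PhSSPh and Bu3P in THF gives the O,S-acetal F10.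
- Tin hydride reduction (Bu3SnH, AIBN, toluene, 80 °C), a known way from mixed thioacetals to cyclic ethers, replaces the sulfur by hydrogen without Lewis acid and without breaking O1–C2.

**Step 6.**
- Risk: C–O coupling of the hindered secondary alcohol may be sluggish. The vinyl iodide may be dehydroiodinated by the carbonate base, or the alkoxide may attack the aryl silyl ether.
- Fallback: the C=C bond is built by olefination instead of the C–O bond by coupling. It sets out from 9 and 7 and comes back at 10.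
- Alcohol 9 is converted with paraformaldehyde and TMSCl into the chloromethyl ether F11, and with PPh3 in toluene into the phosphonium chloride F12.
- Its ylide (KHMDS, THF, −78 °C) olefinates aldehyde 7 in a Wittig reaction.
- The (E)-isomer 10 is separated by chromatography from the (Z)-enol ether F13.

**Further compounds**
F1 | step 10 | {2-(2-methoxyethenyl)-4-(2-methylbut-3-en-2-yl)-5-(3-methylbut-2-enyloxy)phenoxy}triisopropylsilane (E/Z mixture) | COC=Cc1cc(C(C)(C)C=C)c(OCC=C(C)C)cc1O[Si](C(C)C)(C(C)C)C(C)C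
F2 | step 10 | 2-[5-(2-methylbut-3-en-2-yl)-4-(3-methylbut-2-enyloxy)-2-(triisopropylsilyloxy)phenyl]acetaldehyde | O=CCc1cc(C(C)(C)C=C)c(OCC=C(C)C)cc1O[Si](C(C)C)(C(C)C)C(C)C
F3 | step 10 | 2-[5-(2-methylbut-3-en-2-yl)-4-(3-methylbut-2-enyloxy)-2-(triisopropylsilyloxy)phenyl]acetic acid | OC(=O)Cc1cc(C(C)(C)C=C)c(OCC=C(C)C)cc1O[Si](C(C)C)(C(C)C)C(C)C
F4 | step 10 | mixed anhydride of F3 and pivalic acid | CC(C)(C)C(=O)OC(=O)Cc1cc(C(C)(C)C=C)c(OCC=C(C)C)cc1O[Si](C(C)C)(C(C)C)C(C)C
F5 | step 10 | (4R)-4-benzyl-3-{2-[5-(2-methylbut-3-en-2-yl)-4-(3-methylbut-2-enyloxy)-2-(triisopropylsilyloxy)phenyl]acetyl}oxazolidin-2-one | O=C1OC[C@@H](Cc2ccccc2)N1C(=O)Cc1cc(C(C)(C)C=C)c(OCC=C(C)C)cc1O[Si](C(C)C)(C(C)C)C(C)C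
F6 | step 10 | 2-(bromomethyl)-5-(triisopropylsilyloxy)phenyl tert-butyl carbonate | BrCc1ccc(O[Si](C(C)C)(C(C)C)C(C)C)cc1OC(=O)OC(C)(C)C
F7 | step 10 | (4R)-4-benzyl-3-{(2R)-3-[2-(tert-butoxycarbonyloxy)-4-(triisopropylsilyloxy)phenyl]-2-[5-(2-methylbut-3-en-2-yl)-4-(3-methylbut-2-enyloxy)-2-(triisopropylsilyloxy)phenyl]propanoyl}oxazolidin-2-one | O=C1OC[C@@H](Cc2ccccc2)N1C(=O)[C@H](Cc1ccc(O[Si](C(C)C)(C(C)C)C(C)C)cc1OC(=O)OC(C)(C)C)c1cc(C(C)(C)C=C)c(OCC=C(C)C)cc1O[Si](C(C)C)(C(C)C)C(C)C
F8 | step 10 | 2-{(2R)-3-hydroxy-2-[5-(2-methylbut-3-en-2-yl)-4-(3-methylbut-2-enyloxy)-2-(triisopropylsilyloxy)phenyl]propyl}-5-(triisopropylsilyloxy)phenol | OC[C@H](Cc1ccc(O[Si](C(C)C)(C(C)C)C(C)C)cc1O)c1cc(C(C)(C)C=C)c(OCC=C(C)C)cc1O[Si](C(C)C)(C(C)C)C(C)C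
F9 | step 11 | (3R)-3-[5-(2-methylbut-3-en-2-yl)-4-(3-methylbut-2-enyloxy)-2-(triisopropylsilyloxy)phenyl]-7-(triisopropylsilyloxy)chroman-2-ol (anomer mixture) | C=CC(C)(C)c1cc([C@@H]2C(O)Oc3cc(O[Si](C(C)C)(C(C)C)C(C)C)ccc3C2)c(O[Si](C(C)C)(C(C)C)C(C)C)cc1OCC=C(C)C
F10 | step 11 | (3R)-3-[5-(2-methylbut-3-en-2-yl)-4-(3-methylbut-2-enyloxy)-2-(triisopropylsilyloxy)phenyl]-2-(phenylsulfanyl)-7-(triisopropylsilyloxy)chroman (anomer mixture) | C=CC(C)(C)c1cc([C@@H]2C(Sc4ccccc4)Oc3cc(O[Si](C(C)C)(C(C)C)C(C)C)ccc3C2)c(O[Si](C(C)C)(C(C)C)C(C)C)cc1OCC=C(C)C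
F11 | step 6 | [(1S,2R)-2-(chloromethoxy)cyclohexyl]benzene, the chloromethyl ether of 9 | ClCO[C@@H]1CCCC[C@H]1c1ccccc1
F12 | step 6 | triphenyl({[(1R,2S)-2-phenylcyclohexyl]oxy}methyl)phosphonium chloride | [Cl-].c1ccccc1[P+](c1ccccc1)(c1ccccc1)CO[C@@H]1CCCC[C@H]1c1ccccc1
F13 | step 6 | (Z)-isomer of 10 | O(/C=C\c1cc(C(C)(C)C=C)c(OCC=C(C)C)cc1O[Si](C(C)C)(C(C)C)C(C)C)[C@@H]1CCCC[C@H]1c1ccccc1
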